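The runs were computed for an exercise; scatter was added.

3 questions stand on this flask: how far it goes (c), the excess in the product (eP) and the excess in the substrate (eS).

* part of the left-handed substrate and right-handed substrate charged together that has reacted at 5.0 d
* excess of left-handed product over right-handed product in the product at 5.0 d
* excess of right-handed substrate over left-handed substrate among what is left of the two at 5.0 d

in all of them: gas 6.2 mM (held); racemization catalyst 10 mol%; added ligand 86 mM
- Thursday's: left-handed substrate 0.16 M; right-handed substrate 0.16 M; free catalyst 5 mol%; run made earlier
- Monday's: left-handed substrate 0.16 M; right-handed substrate 0.16 M; free catalyst 7.5 mol%; run made earlier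
- Tuesday's: left-handed substrate 0.32 M; right-handed substrate 0.32 M; free catalyst 10 mol%; run made earlier
- flask: left-handed substrate 0.16 M; right-handed substrate 0.16 M; free catalyst 10 mol%; time 5.0 d

- Thursday's (time / d: left-handed substrate / %, right-handed substrate / %, left-handed product / %): 0.625: 44.6, 46.1, 6.4; 1.25: 41.1, 43.0, 9.1; 1.67: 40.2, 42.9, 13.7; 2.50: 39.3, 40.8, 12.8; 3.00: 40.2, 39.6, 12.3
- Monday's (time / d: left-handed substrate / %, right-handed substrate / %, left-handed product / %): 0.250: 45.8, 49.3, 2.8; 0.417: 43.2, 47.6, 5.4; 0.833: 40.1, 45.2, 10.2; 1.67: 37.3, 38.8, 16.3; 3.00: 35.9, 37.6, 18.9
- Tuesday's (time / d: left-handed substrate / %, right-handed substrate / %, left-handed product / %): 0.250: 42.9, 46.2, 8.5; 0.417: 39.1, 42.8, 9.0; 0.833: 32.0, 39.2, 21.0; 1.67: 28.1, 29.6, 30.7; 3.00: 22.5, 23.3, 37.8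

(standard deviation of a reading: 1 percentage point)

- free catalyst is single-handed; left-handed substrate and right-handed substrate are mirror images of each other, charged as a racemate, each of them at the stated concentration
- at the start none of reagent is dissolved
- the numbers in the tables scatter by 1 percentage point (one standard deviation)
- steps thought possible: reagent + free catalyst + left-handed substrate -> free catalyst + left-handed product; reagent + free catalyst -> spent catalyst; reagent + free catalyst + right-handed substrate -> free catalyst + right-handed product; gas <-> reagent; free catalyst + added ligand <-> idle complex; left-handed substrate + racemization catalyst <-> right-handed substrate + racemization catalyst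
- an excess is below zero if the other one leads

**First instants.** At the start the flask holds no dissolved reagent. Gas feeds it in, and both product steps need it. The left-handed substrate then falls faster: Monday's run shows 45.8% against 49.3% of the right-handed at 0.250 d.

**Middle.** Monday's gap between the substrates opens to 5.1 percentage points at 0.833 d, then shrinks to 1.7 points at 3.00 d. At 3.00 d the gaps in the other runs are −0.6 points and 0.8 points, against a scatter of 1 point per reading. So I take the symmetric case as the zero of the scale and put eS near zero, within the scatter.

For the product I use f, the left-handed product's share of what has reacted. The last readings of the three runs pool to f = 68.4%. Equal shares would be no selection. The excess eP is f less the right-handed product's share, so eP = 36.8%.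

**End.** The product steps and the step to spent catalyst both use reagent and free catalyst. Substrate lost per spent catalyst made therefore goes with the substrate present, the reagent level drops out of that ratio, and the logarithm of the substrate follows the spent catalyst. I take the spent part of the catalyst charge as the same share from run to run. Thursday's substrates stand at 80.1% and then 79.8%, flat within the scatter. That gives λ = 0.0282 mM⁻¹: the reach, the logarithm of charged over remaining substrate, per unit of free catalyst charged.

This flask has 16.0 mM of catalyst, so I reckon c = 36.3%.

The forecast says 35%, 41% and 0.3%, on the ground that “Conversion stalls because the catalyst dies”.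

The flask gives 38.3%, 37.6% and 0.610%.

    reagent + free catalyst + left-handed substrate → free catalyst + left-handed product (k = 260 L² mol⁻² h⁻¹)
    reagent + free catalyst → spent catalyst (k = 2.20 L mol⁻¹ h⁻¹)
    reagent + free catalyst + right-handed substrate → free catalyst + right-handed product (k = 110 L² mol⁻² h⁻¹)
    gas ⇌ reagent, rate k4*(csat - [reagent]) (kL = 5.20 h⁻¹)
    free catalyst + added ligand ⇌ idle complex (K = 230 L mol⁻¹, k = 0.290 L mol⁻¹ h⁻¹)
    left-handed substrate + racemization catalyst ⇌ right-handed substrate + racemization catalyst, rate k6*[racemization catalyst]*[left-handed substrate] forward; the back reaction follows from the equilibrium constant (k = 1.90 L mol⁻¹ h⁻¹)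

This flask's own reach at 5.0 d is 0.0302 mM⁻¹, above Thursday's reading. I carry it to the neighbour charged with 17 mol% of free catalyst, other charges and time as in this flask. That neighbour holds 27.2 mM of catalyst, so the reach gives c = 56.0%. The neighbour's simulated c is 55.8%.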